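## The problem

The target is a linear trimer of three chromane units: an upper (2S)-4′,7-dihydroxyflavan with no oxygen at C3, a middle epiafzelechin and a lower, terminal epiafzelechin. The units are joined twice by a bond from the benzylic C4 of one unit to the crowded C8 of ring A of the next.

Seven stereocentres must be set: upper C2 (S) and C4 (R; 2,4-trans), middle C2, C3 and C4 (2,3-cis; 3,4-trans), and lower C2 and C3 (2,3-cis). Within a unit the centres can steer one another. The α-aryl group at upper C2 sends a nucleophile to the β face of the C4 cation, and the 2α-aryl and 3α-oxygen of the middle unit do the same at its C4. The lower 2-aryl group can direct both a hydroboration and a hydride reduction at C3. No centre of one unit controls a centre of another, so each unit must take its absolute configuration from a catalyst or from the chiral pool.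

The molecule tolerates little. The interflavan bonds are benzylic bonds to very electron-rich arenes and are cleaved or scrambled by strong acid. The free phloroglucinol rings oxidise in base and are nucleophilic at C6 as well as C8. Any 2-arylchroman-4-one met on the way opens to a chalcone under base, with loss of C2. The phenols therefore travel as benzyl ethers to one final hydrogenolysis, and the late steps stay near neutral.

The feature that opens a different way is ring A of the lower unit: C5, C7 and C8a carry oxygen while C4a, C6 and C8 do not. This is the alternating pattern of a folded triketide in which C8 is one of the methylene carbons and bears middle C4, while C8a–O1 and C4a–C4 already belong to ring C. Ring A can therefore be closed last, by acylation of C4a with C5, in a chain where C8 is an sp3 carbon already bonded to middle C4 and O1/C8a/C4a/C4 are held as a 2-aryl-2,3-dihydropyran-4-one.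

## Retrosynthesis

**33 back to 25.** No skeletal bond is cut. The nine O–benzyl bonds of 32 and the lower C3–O bond are removed. The cis alcohol of 32 comes from flavan-3-one 31 by hydride delivery anti to the 2-aryl group; 31 comes from the trans alcohol 30, the hydroboration product of flavene 28. Flavene 28 is reached from flavanone 25 through 26 and 27 by carbonyl reduction, benzylation and dehydration. Hydroboration is preferred to hydroxylation of a C3 enolate of 25, because that enolate expels the ring oxygen (chalcone) and would cost lower C2. The forward steps must be non-acidic and must leave the benzylic ethers alone.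

**25 back to 24 (key cut).** The C4a–C5 bond of lower ring A is cut, which removes a whole benzene ring. The neighbouring cut, middle C4 to lower C8 with ring A intact, would need a C4-activated dimer and an arene that picks C8 over C6 without further alkylation. In 24 that carbon is an sp3 methine already bonded to middle C4, so the linkage is fixed by construction. The forward reaction must acylate C4a and nothing else, under a base too mild to touch lower C2.

**24 back to 22.** The C5–OMe ester is traced to a dioxinone. Through the two Lewis-acid alkylations a free β-keto ester would be a competing carbon nucleophile at C6 and could cyclise early. The dioxinone has no α′ hydrogens, and is opened to the methyl ester by heat alone.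

**22 back to 21 and 5.** The upper C4–middle C8 bond is cut. This union has to precede formation of lower ring A, whose C6 would otherwise compete. It has to follow oxidation of middle C4, because a quinone oxidant on a dimer would meet the doubly benzylic upper C4–H. The forward reaction needs C8 over C6 and 2,4-trans.

**21 back to 9 and 19.** The sp3–sp3 bond from middle C4 to the linking methine is cut. In 19 that carbon is a methylene activated by both vinylogous carbonyls, so its silyl dienol ether 20 is formed at one position only. The alternative, a 6-methylpyranone alkylated and then acylated at the same carbon, would face the α′ versus γ enolisation problem of vinylogous esters twice. The forward reaction needs attack on the β face of the C4 cation from 9.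

**9 back to 6.** Only O–benzyl bonds and the C4–O bond are cut. Donor 9 comes from 8 by oxidation of C4–H while that is the only doubly activated benzylic position; 8 comes from 7 and 7 from 6. Compound 6 supplies middle C2 and C3.

**19 back to 11 and 16.** O1–C8a is cut (cyclodehydration of 18, released from 17) and then C4a–C4 (Claisen union of the dianion of 11 with Weinreb amide 16). Both are standard polyketide-assembly reactions, and the one stereocentre is carried in 16.

**16 back to 12 and 13; 11 back to 10.** Amide 16 is the silyl ether of 15, made by asymmetric reduction of β-keto amide 14, the Claisen product of 12 and 13. This reduction sets lower C2. Keto-dioxinone 11 is the γ-acetylation product of 10.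

**5 back to 1 and 3.** Alcohol 5 is the reduction product of flavanone 4. The C2–aryl bond of 4 is cut to chromone 2 (the benzyl ether of 1) and boronic acid 3; the asymmetric conjugate addition sets upper C2.

## Roads not taken

**Alternative 1: Danheiser benzannulation to grow middle ring A on the upper unit.**
- Cut: C8–C8a and C6–C7 of middle ring A.
- Forward key step: the upper flavan with a siloxyethynyl group at C4β (A2) is heated with cyclobutenone A3. Ring opening to a vinylketene, [2+2] addition to the ynol ether, a second 4π opening and 6π closure give phenol A1. In A1, C8 bears the upper unit, C8a carries the free hydroxyl and C4a the cinnamyl chain for ring C.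
- Merits: the upper–middle junction is regiospecific by construction, the three oxygens of ring A emerge differentiated, and the step is thermal and neutral.
- Weak points: A2 is an ynol silyl ether on a secondary benzylic stereocentre and must be made with the 4β configuration intact. After A1 the whole of middle ring C is still to be built (dihydroxylation, closure, inversion at C3). C4 must then be activated on a dimer, and the bond to the lower unit is left to a conventional cation–arene coupling.
- Comparison: for the upper–middle bond this road is better than the chosen plan, which in step 14 relies on the innate C8 and 2,4-trans preferences of a Friedel–Crafts reaction. Against that, the chosen plan takes the middle unit with its centres from 6 and solves the junction that alternative 1 leaves open. Alternative 1 is also clearly longer.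

**Alternative 2: epoxy-arene Friedel–Crafts closure of middle ring C.**
- Cut: C4–C4a of the middle unit.
- Forward key step: a Lewis acid opens trans-epoxide A5 at C4, the carbon benzylic to lower ring A, by attack of the only free ortho carbon of the tethered aryl ether. This gives A4 with the middle C3 hydroxyl free.
- Merits: convergent; anti opening gives 3,4-trans; no arene regiochemistry. The lower unit is taken ready-made from 8, which saves about ten steps, so in step economy this road is better.
- Weak points: C4 of A5 sits on a 2,4,6-trioxygenated arene, so the epoxide is a masked para-quinone methide. It should ionise as it forms, which erodes the stereospecific opening and allows hydride shift to a ketone; making it beside six electron-rich rings is itself doubtful. The benzylic C2–O1 aryl ether must be formed with defined configuration at a carbon prone to SN1 substitution, and can re-ionise under the Lewis acid.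
- Comparison: the chosen plan is longer. It forms its sp3–sp3 bond from an isolable 4-alkoxy donor with a known β preference, and it buys the middle stereotriad instead of creating it under cation-prone conditions.

**Alternative 3: ortho-quinone methide cycloaddition.**
- Cut: O1–C2 and C3–C4 of middle ring C.
- Forward key step: acid ionises diaryl carbinol A7 to an ortho-quinone methide across middle C8a–C4a–C4, which adds (Z)-enol acetate A8 in an inverse-demand hetero-Diels–Alder reaction to give A6.
- Merits: the most convergent road. Ring C and three stereocentres arise in one step from two complete halves, the Z-alkene gives 2,3-cis, the C3 oxygen arrives protected, and the lower unit again comes from 8. If it worked it would be far shorter.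
- Weak points: the quinone methide is planar and the only chiral information is in the remote upper and lower units, so the absolute configuration of all three new centres is uncontrolled. Endo/exo selection decides 3,4-trans. The acetoxy and aryl groups polarise the alkene in opposite senses. The Z-enol acetate can isomerise under acid. Diastereomeric nona-benzyl trimers are hard to separate.
- Comparison: better in convergence and step count, worse in stereocontrol. In the chosen plan every stereocentre is set by a catalyst, by the chiral pool or by a neighbouring centre in the same ring.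

Key step: step 16

Assumption: (−)-epiafzelechin 6 and 7-hydroxychromone 1 are taken as purchasable; the linking methine in 21–24 is an epimer mixture, which is harmless because that carbon becomes aromatic C8 in step 16.

Shorthand in names: Ar = 4-(benzyloxy)phenyl. "Dimer core" = (2S,4R)-7-benzyloxy-2-Ar-chroman-4-yl bonded (4β, 2,4-trans) to C8 of 3,5,7,4′-tetra-O-benzylepiafzelechin; the stated substituent sits at C4β of the epiafzelechin part (3,4-trans). X = 2,2-dimethyl-4-oxo-4H-1,3-dioxin-6-yl. Y = (2S)-2-Ar-4-oxo-3,4-dihydro-2H-pyran-6-yl.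

## Route

Step 1
Reactants: 1 7-hydroxy-4H-chromen-4-one
Product: 2 7-(benzyloxy)-4H-chromen-4-one
Conditions: BnBr, K2CO3, acetone, reflux
Reagents that add atoms: benzyl bromide, BrCc1ccccc1
Why: Williamson etherification of the only acidic hydroxyl; the chromone ring is inert to carbonate in acetone.

Step 2
Reactants: 2 7-(benzyloxy)-4H-chromen-4-one; 3 [4-(benzyloxy)phenyl]boronic acid
Product: 4 (2S)-7-(benzyloxy)-2-[4-(benzyloxy)phenyl]chroman-4-one
Conditions: Pd(OCOCF3)2 (5 mol %), (R)-t-BuPyOx (6 mol %), NH4PF6 (30 mol %), H2O (5 equiv), ClCH2CH2Cl, 60 °C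
Reagents that add atoms: none
Why: Palladium-catalysed asymmetric conjugate addition of an arylboronic acid to a chromone; the cationic aryl–palladium–PyOx complex inserts C2=C3 and water protonates the enolate. The ligand fixes the face of insertion, and the (R)-ligand is chosen on the expectation, from the facial sense of this catalyst with cyclic enones, that it gives the 2S adduct; the non-basic medium avoids chalcone formation.

Step 3
Reactants: 4 (2S)-7-(benzyloxy)-2-[4-(benzyloxy)phenyl]chroman-4-one
Product: 5 (2S,4S)-7-(benzyloxy)-2-[4-(benzyloxy)phenyl]chroman-4-ol (2,4-cis)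
Conditions: NaBH4, MeOH/THF, 0 °C
Reagents that add atoms: none
Why: Borohydride reduction of the aryl ketone; hydride adds anti to the 2-aryl group to give the 2,4-cis alcohol, whose C4 configuration is lost on ionisation in step 14.

Step 4
Reactants: 6 (−)-epiafzelechin, (2R,3R)-2-(4-hydroxyphenyl)chroman-3,5,7-triol
Product: 7 5,7,4′-tri-O-benzylepiafzelechin
Conditions: BnBr (3.3 equiv), K2CO3, DMF, 0 °C → rt
Reagents that add atoms: benzyl bromide, BrCc1ccccc1
Why: Williamson etherification; carbonate deprotonates only the three phenols and leaves the secondary 3-OH free.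

Step 5
Reactants: 7 5,7,4′-tri-O-benzylepiafzelechin
Product: 8 3,5,7,4′-tetra-O-benzylepiafzelechin
Conditions: NaH, BnBr, Bu4NI (cat.), DMF, 0 °C → rt
Reagents that add atoms: benzyl bromide, BrCc1ccccc1
Why: Williamson etherification of the secondary alkoxide; the O3 benzyl ether later shields the α face of C4 and lasts to the final hydrogenolysis.

Step 6
Reactants: 8 3,5,7,4′-tetra-O-benzylepiafzelechin
Product: 9 3,5,7,4′-tetra-O-benzyl-4β-(2-ethoxyethoxy)epiafzelechin (3,4-trans)
Conditions: DDQ, 2-ethoxyethanol, CH2Cl2, rt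
Reagents that add atoms: 2-ethoxyethanol, CCOCCO
Why: Oxidative benzylic C–H functionalisation; DDQ abstracts hydride from C4, the only benzylic position backed by the 5,7-dioxygenated ring, and the cation is trapped by the alcohol trans to the 3-benzyloxy group (4β).

Step 7
Reactants: 10 2,2,6-trimethyl-4H-1,3-dioxin-4-one
Product: 11 2,2-dimethyl-6-(2-oxopropyl)-4H-1,3-dioxin-4-one
Conditions: 10 (2 equiv), LiN(SiMe3)2 (2 equiv), THF, −78 °C; AcCl (1 equiv), −78 °C
Reagents that add atoms: acetyl chloride, CC(Cl)=O
Why: γ-Selective C-acylation of the dioxinone lithium dienolate, which has no α′ hydrogen; the second equivalent of dienolate is consumed by the more acidic product.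

Step 8
Reactants: 12 methyl 4-(benzyloxy)benzoate; 13 N-methoxy-N-methylacetamide
Product: 14 3-[4-(benzyloxy)phenyl]-N-methoxy-N-methyl-3-oxopropanamide
Conditions: 13, LiN(iPr)2 (2.2 equiv), THF, −78 °C; then 12, −78 → 0 °C
Reagents that add atoms: none
Why: Crossed Claisen condensation of the acetamide lithium enolate with a non-enolisable aryl ester, driven by deprotonation of the β-keto amide.

Step 9
Reactants: 14 3-[4-(benzyloxy)phenyl]-N-methoxy-N-methyl-3-oxopropanamide
Product: 15 (3S)-3-[4-(benzyloxy)phenyl]-3-hydroxy-N-methoxy-N-methylpropanamide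
Conditions: RuCl(p-cymene)[(S,S)-TsDPEN] (1 mol %), HCO2H/Et3N (5:2), CH2Cl2, 30 °C
Reagents that add atoms: none
Why: Noyori asymmetric transfer hydrogenation of an aryl ketone; with the (S,S)-ligand hydride reaches the face that gives the (S)-benzylic alcohol, as for simple aryl alkyl ketones (arene CH–π contact in the six-membered transition state). This centre becomes lower C2.

Step 10
Reactants: 15 (3S)-3-[4-(benzyloxy)phenyl]-3-hydroxy-N-methoxy-N-methylpropanamide
Product: 16 (3S)-3-[4-(benzyloxy)phenyl]-3-(tert-butyldimethylsilyloxy)-N-methoxy-N-methylpropanamide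
Conditions: TBSCl, imidazole, DMF, rt
Reagents that add atoms: tert-butyldimethylsilyl chloride, CC(C)(C)[Si](C)(C)Cl
Why: Silylation of the secondary alcohol, which prevents retro-aldol cleavage and alkoxide interference in the Claisen step.

Step 11
Reactants: 11 2,2-dimethyl-6-(2-oxopropyl)-4H-1,3-dioxin-4-one; 16 (3S)-3-[4-(benzyloxy)phenyl]-3-(tert-butyldimethylsilyloxy)-N-methoxy-N-methylpropanamide
Product: 17 6-[(6S)-6-[4-(benzyloxy)phenyl]-6-(tert-butyldimethylsilyloxy)-2,4-dioxohexyl]-2,2-dimethyl-4H-1,3-dioxin-4-one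
Conditions: 11 (1.3 equiv), LiN(iPr)2 (2.1 equiv per 11), THF, −78 °C; then 16, −78 → −30 °C
Reagents that add atoms: none
Why: Claisen-type acylation of the keto-dioxinone dianion at its terminal methyl carbon by the Weinreb amide; the chelated tetrahedral intermediate stops the addition at the ketone.

Step 12
Reactants: 17 6-[(6S)-6-[4-(benzyloxy)phenyl]-6-(tert-butyldimethylsilyloxy)-2,4-dioxohexyl]-2,2-dimethyl-4H-1,3-dioxin-4-one
Product: 19 6-{[(2S)-2-[4-(benzyloxy)phenyl]-4-oxo-3,4-dihydro-2H-pyran-6-yl]methyl}-2,2-dimethyl-4H-1,3-dioxin-4-one, via hydroxy diketone 18 (not isolated)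
Conditions: aq. HF (48%), MeCN, 0 °C → rt
Reagents that add atoms: none
Why: The silyl ether is cleaved and the δ-hydroxy β-diketone cyclodehydrates (hemiketal at the distal carbonyl, loss of water) to the 2,3-dihydropyran-4-one; the carbinol C–O bond is not broken, so the S configuration is kept.

Step 13
Reactants: 19 6-{[(2S)-2-[4-(benzyloxy)phenyl]-4-oxo-3,4-dihydro-2H-pyran-6-yl]methyl}-2,2-dimethyl-4H-1,3-dioxin-4-one; 9 3,5,7,4′-tetra-O-benzyl-4β-(2-ethoxyethoxy)epiafzelechin
Product: 21 3,5,7,4′-tetra-O-benzylepiafzelechin carrying at C4β the methine CH(X)(Y) (both methine epimers), via silyl dienol ether 20 (not isolated)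
Conditions: 19 (1.3 equiv), Et3N, TMSOTf, CH2Cl2, 0 °C; then 9, TMSOTf, −78 → −40 °C
Reagents that add atoms: none
Why: Vinylogous Mukaiyama-type alkylation; soft enolisation at the doubly vinylogous methylene gives the silyl dienol ether, whose terminal carbon traps the C4 cation released from 9. Attack is on the β face, trans to the 3-benzyloxy and 2-aryl groups (4β, 3,4-trans); the new methine forms as both epimers, which converge in step 16.

Step 14
Reactants: 21 3,5,7,4′-tetra-O-benzylepiafzelechin carrying at C4β the methine CH(X)(Y); 5 (2S,4S)-7-(benzyloxy)-2-[4-(benzyloxy)phenyl]chroman-4-ol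
Product: 22 dimer core carrying at middle C4β the methine CH(X)(Y)
Conditions: TMSOTf (0.2 equiv), 4 Å molecular sieves, CH2Cl2, −78 → −30 °C
Reagents that add atoms: none
Why: Friedel–Crafts alkylation; the flavan-4-ol ionises to a benzylic cation stabilised by O1 and the 7-benzyloxy group and is attacked by C8 of middle ring A, the most nucleophilic free arene position (C6 lies between two benzyloxy groups). Quasi-axial attack anti to the 2-aryl group gives the 2,4-trans (4β, 4R) linkage.

Step 15
Reactants: 22 dimer core carrying at middle C4β the methine CH(X)(Y)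
Product: 24 methyl 4-(dimer core-4β-yl)-3-oxo-4-[(2S)-2-Ar-4-oxo-3,4-dihydro-2H-pyran-6-yl]butanoate (both C4 epimers), via acylketene 23 (not isolated)
Conditions: MeOH (excess), toluene, 110 °C, sealed tube
Reagents that add atoms: methanol, CO
Why: Thermal retro-[4+2] of the dioxinone expels acetone and the acylketene is captured by methanol, giving the β-keto methyl ester under neutral conditions.

Step 16
Reactants: 24 methyl 4-(dimer core-4β-yl)-3-oxo-4-[(2S)-2-Ar-4-oxo-3,4-dihydro-2H-pyran-6-yl]butanoate
Product: 25 dimer core bonded from middle C4β to C8 of (2S)-4′-O-benzyl-5,7-dihydroxyflavanone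
Conditions: Mg(OMe)2 (4 equiv), MeOH/THF, rt → 45 °C; cold 0.5 M HCl work-up
Reagents that add atoms: none
Why: Mg(OMe)2 reversibly removes the β-keto ester methylene proton and the methine C8–H, which is α to the C7 ketone and γ to the pyranone carbonyl; the C8 anion is an extended enolate running through C8a=C4a to O4, and its α-carbon C4a adds to the ester carbonyl C5. Loss of methoxide gives a cyclohexenetrione that tautomerises at once to the 5,7-dihydroxy aromatic ring, which makes the sequence irreversible and drains the proton-transfer equilibria through this channel. The closest known reaction type is the Claisen-mode (Dieckmann) cyclisation of 3,5,7-triketo esters to acylphloroglucinols with alkoxide or magnesium alkoxide bases; here the C4/C8a diketone is held as the vinylogous ester of the dihydropyranone. Ring A closes by a 6-(enolexo)-exo-trig acyl substitution, the only six-membered closure open to C4a. No stereocentre is created: pyranone C2 is carried over unchanged and C8 becomes aromatic, so both epimers of 24 give one product. The step needs C-acylation at C4a in preference to aldol attack of C6 on the pyranone carbonyl, lactonisation to a pyrone, and opening of the pyranone. The aldol adduct is bridged and cannot dehydrate, so it reverts; the pyrone path is closed because O1 is already alkylated; and E1cB opening at C2 would need deprotonation of the far less acidic C3–H2, which this base should not reach. Magnesium chelation of the 1,3-dicarbonyl unit also holds C5 near C4a.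

Step 17
Reactants: 25 dimer core bonded from middle C4β to C8 of (2S)-4′-O-benzyl-5,7-dihydroxyflavanone
Product: 26 dimer core bonded from middle C4β to C8 of (2S,4S)-2-Ar-chroman-4,5,7-triol (2,4-cis)
Conditions: NaBH4, THF/EtOH, 0 °C → rt; acetone quench, pH 7 buffer
Reagents that add atoms: none
Why: Borohydride reduction of the flavanone carbonyl, a known conversion of 5,7-dihydroxyflavanones into flavan-4-ols. Doing it before benzylation removes the enolisable ketone, so the basic alkylation that follows cannot open ring C to a chalcone and scramble C2; the new C4 centre (hydride anti to the aryl group) is removed in step 19.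

Step 18
Reactants: 26 dimer core bonded from middle C4β to C8 of (2S,4S)-2-Ar-chroman-4,5,7-triol
Product: 27 dimer core bonded from middle C4β to C8 of (2S,4S)-5,7-bis(benzyloxy)-2-Ar-chroman-4-ol
Conditions: BnBr, K2CO3, DMF, rt
Reagents that add atoms: benzyl bromide, BrCc1ccccc1
Why: Williamson etherification of the two new phenols; carbonate does not deprotonate the benzylic 4-OH.

Step 19
Reactants: 27 dimer core bonded from middle C4β to C8 of (2S,4S)-5,7-bis(benzyloxy)-2-Ar-chroman-4-ol
Product: 28 dimer core bonded from middle C4β to C8 of (2S)-5,7-bis(benzyloxy)-2-Ar-2H-chromene (flav-3-ene)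
Conditions: Ph2S[OC(CF3)2Ph]2 (Martin sulfurane), CH2Cl2, 0 °C → rt, dark, argon
Reagents that add atoms: none
Why: Dehydration of the benzylic secondary alcohol through its alkoxysulfurane under neutral conditions; the 2H-chromene forms without free acid that could ionise the interflavan bonds and is used at once.

Step 20
Reactants: 28 dimer core bonded from middle C4β to C8 of (2S)-5,7-bis(benzyloxy)-2-Ar-2H-chromene
Product: 30 dimer core bonded from middle C4β to C8 of 5,7,4′-tri-O-benzylafzelechin (2R,3S; 2,3-trans), via alkylborane 29 (not isolated)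
Conditions: BH3·THF, THF, 0 °C → rt; then NaOH aq, H2O2, 0 °C
Reagents that add atoms: hydrogen peroxide, OO
Why: Hydroboration–oxidation of the styrene-type alkene; boron adds to C3, away from the aryl-bearing C4, on the face anti to the 2-aryl group, and oxidation with retention gives the 2,3-trans alcohol.

Step 21
Reactants: 30 dimer core bonded from middle C4β to C8 of 5,7,4′-tri-O-benzylafzelechin
Product: 31 dimer core bonded from middle C4β to C8 of (2R)-5,7-bis(benzyloxy)-2-Ar-chroman-3-one
Conditions: Dess–Martin periodinane, NaHCO3, CH2Cl2, rt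
Reagents that add atoms: none
Why: Dess–Martin oxidation of the only free hydroxyl to the flavan-3-one under buffered conditions that should not epimerise C2.

Step 22
Reactants: 31 dimer core bonded from middle C4β to C8 of (2R)-5,7-bis(benzyloxy)-2-Ar-chroman-3-one
Product: 32 nona-O-benzyl ether of the target: dimer core bonded from middle C4β to C8 of 5,7,4′-tri-O-benzylepiafzelechin (2R,3R)
Conditions: LiBH(sBu)3, THF, −78 °C; then NaOH aq, H2O2, 0 °C
Reagents that add atoms: none
Why: The bulky hydride adds to the C3 carbonyl from the face opposite the 2-aryl group and gives the 2,3-cis (3α) alcohol of the epiafzelechin unit.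

Step 23
Reactants: 32 nona-O-benzyl ether of the target
Product: 33 (2S)-4′,7-dihydroxyflavan-(4β→8)-epiafzelechin-(4β→8)-epiafzelechin (CNP0257624.1)
Conditions: H2 (1 atm), Pd(OH)2/C, THF/MeOH/H2O, rt
Reagents that add atoms: none
Why: Hydrogenolysis of all nine benzyl ethers under neutral conditions; the interflavan bonds and the chromane C2–O bonds should be retained, as is usual for benzylated oligoflavans.

## Compound list

1 | 7-hydroxy-4H-chromen-4-one | O=c1ccoc2cc(O)ccc12 | starting material
2 | 7-(benzyloxy)-4H-chromen-4-one | O=c1ccoc2cc(OCc3ccccc3)ccc12 | intermediate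
3 | [4-(benzyloxy)phenyl]boronic acid | OB(O)c1ccc(OCc2ccccc2)cc1 | starting material
4 | (2S)-7-(benzyloxy)-2-[4-(benzyloxy)phenyl]chroman-4-one | O=C1C[C@@H](c2ccc(OCc3ccccc3)cc2)Oc2cc(OCc3ccccc3)ccc12 | intermediate
5 | (2S,4S)-7-(benzyloxy)-2-[4-(benzyloxy)phenyl]chroman-4-ol | O[C@H]1C[C@@H](c2ccc(OCc3ccccc3)cc2)Oc2cc(OCc3ccccc3)ccc12 | intermediate
6 | (−)-epiafzelechin | c1c(O)cc(O)c2c1O[C@H](c1ccc(O)cc1)[C@H](O)C2 | starting material
7 | 5,7,4′-tri-O-benzylepiafzelechin | c1c(OCc5ccccc5)cc(OCc5ccccc5)c2c1O[C@H](c1ccc(OCc5ccccc5)cc1)[C@H](O)C2 | intermediate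
8 | 3,5,7,4′-tetra-O-benzylepiafzelechin | c1c(OCc5ccccc5)cc(OCc5ccccc5)c2c1O[C@H](c1ccc(OCc5ccccc5)cc1)[C@H](OCc5ccccc5)C2 | intermediate
9 | 3,5,7,4′-tetra-O-benzyl-4β-(2-ethoxyethoxy)epiafzelechin | c1c(OCc5ccccc5)cc(OCc5ccccc5)c2c1O[C@H](c1ccc(OCc5ccccc5)cc1)[C@H](OCc5ccccc5)[C@H]2OCCOCC | intermediate
10 | 2,2,6-trimethyl-4H-1,3-dioxin-4-one | CC1=CC(=O)OC(C)(C)O1 | starting material
11 | 2,2-dimethyl-6-(2-oxopropyl)-4H-1,3-dioxin-4-one | CC(=O)CC1=CC(=O)OC(C)(C)O1 | intermediate
12 | methyl 4-(benzyloxy)benzoate | COC(=O)c1ccc(OCc2ccccc2)cc1 | starting material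
13 | N-methoxy-N-methylacetamide | CON(C)C(C)=O | starting material
14 | 3-[4-(benzyloxy)phenyl]-N-methoxy-N-methyl-3-oxopropanamide | CON(C)C(=O)CC(=O)c1ccc(OCc2ccccc2)cc1 | intermediate
15 | (3S)-3-[4-(benzyloxy)phenyl]-3-hydroxy-N-methoxy-N-methylpropanamide | CON(C)C(=O)C[C@H](O)c1ccc(OCc2ccccc2)cc1 | intermediate
16 | (3S)-3-[4-(benzyloxy)phenyl]-3-(tert-butyldimethylsilyloxy)-N-methoxy-N-methylpropanamide | CON(C)C(=O)C[C@H](O[Si](C)(C)C(C)(C)C)c1ccc(OCc2ccccc2)cc1 | intermediate
17 | 6-[(6S)-6-[4-(benzyloxy)phenyl]-6-(tert-butyldimethylsilyloxy)-2,4-dioxohexyl]-2,2-dimethyl-4H-1,3-dioxin-4-one | CC1(C)OC(=O)C=C(CC(=O)CC(=O)C[C@H](O[Si](C)(C)C(C)(C)C)c2ccc(OCc3ccccc3)cc2)O1 | intermediate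
18 | 6-[(6S)-6-[4-(benzyloxy)phenyl]-6-hydroxy-2,4-dioxohexyl]-2,2-dimethyl-4H-1,3-dioxin-4-one | CC1(C)OC(=O)C=C(CC(=O)CC(=O)C[C@H](O)c2ccc(OCc3ccccc3)cc2)O1 | intermediate
19 | 6-{[(2S)-2-[4-(benzyloxy)phenyl]-4-oxo-3,4-dihydro-2H-pyran-6-yl]methyl}-2,2-dimethyl-4H-1,3-dioxin-4-one | O=C1C[C@@H](c2ccc(OCc3ccccc3)cc2)OC(CC2=CC(=O)OC(C)(C)O2)=C1 | intermediate
20 | (2S)-2-[4-(benzyloxy)phenyl]-6-[(2,2-dimethyl-4-oxo-4H-1,3-dioxin-6-yl)methylidene]-4-(trimethylsilyloxy)-3,6-dihydro-2H-pyran | C[Si](C)(C)OC1=CC(=CC2=CC(=O)OC(C)(C)O2)O[C@H](c2ccc(OCc3ccccc3)cc2)C1 | intermediate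
21 | 3,5,7,4′-tetra-O-benzylepiafzelechin carrying at C4β the methine CH(X)(Y) | c1c(OCc5ccccc5)cc(OCc5ccccc5)c2c1O[C@H](c1ccc(OCc5ccccc5)cc1)[C@H](OCc5ccccc5)[C@H]2C(C1=CC(=O)OC(C)(C)O1)C1=CC(=O)C[C@@H](c2ccc(OCc5ccccc5)cc2)O1 | intermediate
22 | dimer core carrying at middle C4β the methine CH(X)(Y) | c5ccccc5COc1ccc([C@@H]2C[C@@H](c3c(OCc5ccccc5)cc(OCc5ccccc5)c4c3O[C@H](c3ccc(OCc5ccccc5)cc3)[C@H](OCc5ccccc5)[C@H]4C(C3=CC(=O)OC(C)(C)O3)C3=CC(=O)C[C@@H](c4ccc(OCc5ccccc5)cc4)O3)c3ccc(OCc5ccccc5)cc3O2)cc1 | intermediate
23 | acylketene from 22: dimer core carrying at middle C4β the methine CH(Y)–C(=O)–CH=C=O | c5ccccc5COc1ccc([C@@H]2C[C@@H](c3c(OCc5ccccc5)cc(OCc5ccccc5)c4c3O[C@H](c3ccc(OCc5ccccc5)cc3)[C@H](OCc5ccccc5)[C@H]4C(C(=O)C=C=O)C3=CC(=O)C[C@@H](c4ccc(OCc5ccccc5)cc4)O3)c3ccc(OCc5ccccc5)cc3O2)cc1 | intermediate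
24 | methyl 4-(dimer core-4β-yl)-3-oxo-4-[(2S)-2-Ar-4-oxo-3,4-dihydro-2H-pyran-6-yl]butanoate | c5ccccc5COc1ccc([C@@H]2C[C@@H](c3c(OCc5ccccc5)cc(OCc5ccccc5)c4c3O[C@H](c3ccc(OCc5ccccc5)cc3)[C@H](OCc5ccccc5)[C@H]4C(C(=O)CC(=O)OC)C3=CC(=O)C[C@@H](c4ccc(OCc5ccccc5)cc4)O3)c3ccc(OCc5ccccc5)cc3O2)cc1 | intermediate
25 | dimer core bonded from middle C4β to C8 of (2S)-4′-O-benzyl-5,7-dihydroxyflavanone | c5ccccc5COc1ccc([C@@H]2C[C@@H](c3c(OCc5ccccc5)cc(OCc5ccccc5)c4c3O[C@H](c3ccc(OCc5ccccc5)cc3)[C@H](OCc5ccccc5)[C@H]4c3c(O)cc(O)c4c3O[C@H](c3ccc(OCc5ccccc5)cc3)CC4=O)c3ccc(OCc5ccccc5)cc3O2)cc1 | intermediate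
26 | dimer core bonded from middle C4β to C8 of (2S,4S)-2-Ar-chroman-4,5,7-triol | c5ccccc5COc1ccc([C@@H]2C[C@@H](c3c(OCc5ccccc5)cc(OCc5ccccc5)c4c3O[C@H](c3ccc(OCc5ccccc5)cc3)[C@H](OCc5ccccc5)[C@H]4c3c(O)cc(O)c4c3O[C@H](c3ccc(OCc5ccccc5)cc3)C[C@@H]4O)c3ccc(OCc5ccccc5)cc3O2)cc1 | intermediate
27 | dimer core bonded from middle C4β to C8 of (2S,4S)-5,7-bis(benzyloxy)-2-Ar-chroman-4-ol | c5ccccc5COc1ccc([C@@H]2C[C@@H](c3c(OCc5ccccc5)cc(OCc5ccccc5)c4c3O[C@H](c3ccc(OCc5ccccc5)cc3)[C@H](OCc5ccccc5)[C@H]4c3c(OCc5ccccc5)cc(OCc5ccccc5)c4c3O[C@H](c3ccc(OCc5ccccc5)cc3)C[C@@H]4O)c3ccc(OCc5ccccc5)cc3O2)cc1 | intermediate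
28 | dimer core bonded from middle C4β to C8 of (2S)-5,7-bis(benzyloxy)-2-Ar-2H-chromene | c5ccccc5COc1ccc([C@@H]2C[C@@H](c3c(OCc5ccccc5)cc(OCc5ccccc5)c4c3O[C@H](c3ccc(OCc5ccccc5)cc3)[C@H](OCc5ccccc5)[C@H]4c3c(OCc5ccccc5)cc(OCc5ccccc5)c4c3O[C@H](c3ccc(OCc5ccccc5)cc3)C=C4)c3ccc(OCc5ccccc5)cc3O2)cc1 | intermediate
29 | 3β-boryl adduct of 28 (lower unit 2,3-trans, boron at C3) | c5ccccc5COc1ccc([C@@H]2C[C@@H](c3c(OCc5ccccc5)cc(OCc5ccccc5)c4c3O[C@H](c3ccc(OCc5ccccc5)cc3)[C@H](OCc5ccccc5)[C@H]4c3c(OCc5ccccc5)cc(OCc5ccccc5)c4c3O[C@H](c3ccc(OCc5ccccc5)cc3)[C@@H](B)C4)c3ccc(OCc5ccccc5)cc3O2)cc1 | intermediate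
30 | dimer core bonded from middle C4β to C8 of 5,7,4′-tri-O-benzylafzelechin (2R,3S) | c5ccccc5COc1ccc([C@@H]2C[C@@H](c3c(OCc5ccccc5)cc(OCc5ccccc5)c4c3O[C@H](c3ccc(OCc5ccccc5)cc3)[C@H](OCc5ccccc5)[C@H]4c3c(OCc5ccccc5)cc(OCc5ccccc5)c4c3O[C@H](c3ccc(OCc5ccccc5)cc3)[C@@H](O)C4)c3ccc(OCc5ccccc5)cc3O2)cc1 | intermediate
31 | dimer core bonded from middle C4β to C8 of (2R)-5,7-bis(benzyloxy)-2-Ar-chroman-3-one | c5ccccc5COc1ccc([C@@H]2C[C@@H](c3c(OCc5ccccc5)cc(OCc5ccccc5)c4c3O[C@H](c3ccc(OCc5ccccc5)cc3)[C@H](OCc5ccccc5)[C@H]4c3c(OCc5ccccc5)cc(OCc5ccccc5)c4c3O[C@H](c3ccc(OCc5ccccc5)cc3)C(=O)C4)c3ccc(OCc5ccccc5)cc3O2)cc1 | intermediate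
32 | nona-O-benzyl ether of the target | c5ccccc5COc1ccc([C@@H]2C[C@@H](c3c(OCc5ccccc5)cc(OCc5ccccc5)c4c3O[C@H](c3ccc(OCc5ccccc5)cc3)[C@H](OCc5ccccc5)[C@H]4c3c(OCc5ccccc5)cc(OCc5ccccc5)c4c3O[C@H](c3ccc(OCc5ccccc5)cc3)[C@H](O)C4)c3ccc(OCc5ccccc5)cc3O2)cc1 | intermediate
33 | (2S)-4′,7-dihydroxyflavan-(4β→8)-epiafzelechin-(4β→8)-epiafzelechin | Oc1ccc([C@@H]2C[C@@H](c3c(O)cc(O)c4c3O[C@H](c3ccc(O)cc3)[C@H](O)[C@H]4c3c(O)cc(O)c4c3O[C@H](c3ccc(O)cc3)[C@H](O)C4)c3ccc(O)cc3O2)cc1 | target

## Step count and least certain steps

Total: 23 steps. Longest linear sequence: 16 steps (steps 8–13, then 14–23).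

**Step 16 (key step).** The most likely failure is that the ester is switched off by enolisation of the adjacent methylene while methoxide slowly cleaves the C7–C8 bond in a retro-Claisen sense. Prolonged basic treatment could also open the pyranone at C2 and erode that centre. The fallback avoids base altogether. It sets out from 22, which is heated in dilute toluene at 110 °C without methanol. The acylketene 23 then has no external trap; enolisation of its C7 carbonyl toward C8 gives a dienylketene that closes by 6π-electrocyclisation, the final event of a Danheiser-type benzannulation. This forms the same C4a–C5 bond and tautomerises to 25, where the route is rejoined without passing through 24. The detour makes no compound outside the list (F0).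

**Step 13.** Carbon–carbon bond formation at the hindered terminal carbon of 20 may be slower than loss of a proton from the flavanyl cation, or may be diverted to the less substituted α-carbon of the dienol ether. The fallback builds the methine on the flavan one bond at a time. It sets out from 9, which is alkylated under the same Lewis acid conditions with the unhindered silyl dienol ether of 10, trimethyl[(2,2-dimethyl-6-methylidene-6H-1,3-dioxin-4-yl)oxy]silane F1 (from 10 with LiN(iPr)2 and TMSCl). This gives 3,5,7,4′-tetra-O-benzyl-4β-[(2,2-dimethyl-4-oxo-4H-1,3-dioxin-6-yl)methyl]epiafzelechin F2. γ-Deprotonation of F2 with LiN(SiMe3)2 and acetylation with AcCl gives the keto-dioxinone F3. The dianion of F3 is acylated at its methyl group with 16 to give the silyloxy diketone F4, and aqueous HF then removes the silyl group and closes the pyranone. The route is rejoined at 21.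

**Step 14.** The risks are poor facial selectivity at upper C4 (2,4-cis beside 2,4-trans), some attack at C6, and loss of the cation to the flavene, all on a valuable nucleophile. The fallback changes the order of events. It sets out from 5 and 8: the cation from 5 is coupled with an excess of the simple monomer 8 to give hexa-O-benzyl (2S)-4′,7-dihydroxyflavan-(4β→8)-epiafzelechin F5, so that isomers are separated at the small dimer stage. F5 is oxidised with DDQ and 2-ethoxyethanol to its middle 4β-(2-ethoxyethoxy) derivative F6, which is coupled with 20 as in step 13. The route is rejoined at 22. The price is that the oxidant must distinguish the middle C4–H2 from the doubly benzylic upper C4–H.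

**Step 17.** Reduction of a carbonyl deactivated by two phenoxides may stall. The flavan-4-ol with free ortho and para phenols may ionise to a quinone methide and be reduced further or oligomerise. The fallback sets out from 25. Mitsunobu benzylation (BnOH, PPh3, DIAD; neutral, so no chalcone opening) of the acidic 7-OH gives the 7-O-benzyl-5-hydroxyflavanone F7, whose hydrogen-bonded carbonyl is reduced cleanly by NaBH4 to the 7-O-benzyl-5-hydroxyflavan-4-ol F8. The remaining phenol is then benzylated with BnBr and K2CO3, and the route is rejoined at 27.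

**Step 2.** Protodeboronation of the electron-rich boronic acid and low reactivity of the 7-alkoxychromone may limit conversion, and the enantioselectivity may fall short. The fallback sets out from 2 and 3, which are joined with an achiral catalyst (Pd(OCOCF3)2 with 2,2′-bipyridine) to give racemic 7-(benzyloxy)-2-[4-(benzyloxy)phenyl]chroman-4-one F9. Transfer hydrogenation with RuCl(p-cymene)[(S,S)-TsDPEN] then acts as a kinetic resolution: the 2S enantiomer should be reduced faster to the 2,4-cis alcohol, and the unreacted 2R ketone is separated. The route is rejoined at 5.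

## Further compounds

F0 | step 16 | none | none
F1 | step 13 | trimethyl[(2,2-dimethyl-6-methylidene-6H-1,3-dioxin-4-yl)oxy]silane | C=C1C=C(O[Si](C)(C)C)OC(C)(C)O1
F2 | step 13 | 3,5,7,4′-tetra-O-benzyl-4β-[(2,2-dimethyl-4-oxo-4H-1,3-dioxin-6-yl)methyl]epiafzelechin | c1c(OCc5ccccc5)cc(OCc5ccccc5)c2c1O[C@H](c1ccc(OCc5ccccc5)cc1)[C@H](OCc5ccccc5)[C@H]2CC1=CC(=O)OC(C)(C)O1
F3 | step 13 | 3,5,7,4′-tetra-O-benzylepiafzelechin carrying at C4β the methine CH(X)(acetyl) | c1c(OCc5ccccc5)cc(OCc5ccccc5)c2c1O[C@H](c1ccc(OCc5ccccc5)cc1)[C@H](OCc5ccccc5)[C@H]2C(C(C)=O)C1=CC(=O)OC(C)(C)O1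
F4 | step 13 | 3,5,7,4′-tetra-O-benzylepiafzelechin carrying at C4β the methine CH(X)[C(=O)CH2C(=O)CH2CH(OTBS)Ar] with (S)-carbinol | c1c(OCc5ccccc5)cc(OCc5ccccc5)c2c1O[C@H](c1ccc(OCc5ccccc5)cc1)[C@H](OCc5ccccc5)[C@H]2C(C(=O)CC(=O)C[C@H](O[Si](C)(C)C(C)(C)C)c1ccc(OCc5ccccc5)cc1)C1=CC(=O)OC(C)(C)O1
F5 | step 14 | hexa-O-benzyl (2S)-4′,7-dihydroxyflavan-(4β→8)-epiafzelechin | c5ccccc5COc1ccc([C@@H]2C[C@@H](c3c(OCc5ccccc5)cc(OCc5ccccc5)c4c3O[C@H](c3ccc(OCc5ccccc5)cc3)[C@H](OCc5ccccc5)C4)c3ccc(OCc5ccccc5)cc3O2)cc1
F6 | step 14 | hexa-O-benzyl (2S)-4′,7-dihydroxyflavan-(4β→8)-4β-(2-ethoxyethoxy)epiafzelechin | c5ccccc5COc1ccc([C@@H]2C[C@@H](c3c(OCc5ccccc5)cc(OCc5ccccc5)c4c3O[C@H](c3ccc(OCc5ccccc5)cc3)[C@H](OCc5ccccc5)[C@H]4OCCOCC)c3ccc(OCc5ccccc5)cc3O2)cc1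
F7 | step 17 | dimer core bonded from middle C4β to C8 of (2S)-7,4′-di-O-benzyl-5-hydroxyflavanone | c5ccccc5COc1ccc([C@@H]2C[C@@H](c3c(OCc5ccccc5)cc(OCc5ccccc5)c4c3O[C@H](c3ccc(OCc5ccccc5)cc3)[C@H](OCc5ccccc5)[C@H]4c3c(OCc5ccccc5)cc(O)c4c3O[C@H](c3ccc(OCc5ccccc5)cc3)CC4=O)c3ccc(OCc5ccccc5)cc3O2)cc1
F8 | step 17 | dimer core bonded from middle C4β to C8 of (2S,4S)-7-benzyloxy-2-Ar-chroman-4,5-diol | c5ccccc5COc1ccc([C@@H]2C[C@@H](c3c(OCc5ccccc5)cc(OCc5ccccc5)c4c3O[C@H](c3ccc(OCc5ccccc5)cc3)[C@H](OCc5ccccc5)[C@H]4c3c(OCc5ccccc5)cc(O)c4c3O[C@H](c3ccc(OCc5ccccc5)cc3)C[C@@H]4O)c3ccc(OCc5ccccc5)cc3O2)cc1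
F9 | step 2 | racemic 7-(benzyloxy)-2-[4-(benzyloxy)phenyl]chroman-4-one | O=C1CC(c2ccc(OCc3ccccc3)cc2)Oc2cc(OCc3ccccc3)ccc12
A1 | alternative 1 | 3-benzyloxy-2-[(E)-3-(4-benzyloxyphenyl)prop-2-enyl]-6-[(2S,4R)-7-benzyloxy-2-(4-benzyloxyphenyl)chroman-4-yl]-5-(triisopropylsilyloxy)phenol | c5ccccc5COc1ccc([C@@H]2C[C@@H](c3c(O)c(C/C=C/c4ccc(OCc5ccccc5)cc4)c(OCc5ccccc5)cc3O[Si](C(C)C)(C(C)C)C(C)C)c3ccc(OCc5ccccc5)cc3O2)cc1
A2 | alternative 1 | (2S)-7-benzyloxy-2-(4-benzyloxyphenyl)-4β-[(triisopropylsilyloxy)ethynyl]chromane (2,4-trans) | c5ccccc5COc1ccc([C@@H]2C[C@@H](C#CO[Si](C(C)C)(C(C)C)C(C)C)c3ccc(OCc5ccccc5)cc3O2)cc1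
A3 | alternative 1 | 3-(benzyloxy)-4-[(E)-3-(4-benzyloxyphenyl)prop-2-enyl]cyclobut-2-en-1-one | O=C1C=C(OCc2ccccc2)C1C/C=C/c1ccc(OCc2ccccc2)cc1
A4 | alternative 2 | nona-O-benzyl trimer with the middle C3 hydroxyl free | c5ccccc5COc1ccc([C@@H]2C[C@@H](c3c(OCc5ccccc5)cc(OCc5ccccc5)c4c3O[C@H](c3ccc(OCc5ccccc5)cc3)[C@H](O)[C@H]4c3c(OCc5ccccc5)cc(OCc5ccccc5)c4c3O[C@H](c3ccc(OCc5ccccc5)cc3)[C@H](OCc5ccccc5)C4)c3ccc(OCc5ccccc5)cc3O2)cc1
A5 | alternative 2 | trans-epoxide: aryl ether of the C8-flavanyl 3,5-bis(benzyloxy)phenol with 1-(4-benzyloxyphenyl)-2,3-epoxy-3-(3,5,7,4′-tetra-O-benzylepiafzelechin-8-yl)propan-1-ol | c5ccccc5COc1ccc([C@@H]2C[C@@H](c3c(OCc5ccccc5)cc(OCc5ccccc5)cc3O[C@H](c3ccc(OCc5ccccc5)cc3)[C@@H]9O[C@H]9c3c(OCc5ccccc5)cc(OCc5ccccc5)c4c3O[C@H](c3ccc(OCc5ccccc5)cc3)[C@H](OCc5ccccc5)C4)c3ccc(OCc5ccccc5)cc3O2)cc1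
A6 | alternative 3 | nona-O-benzyl trimer with the middle C3 acetate | c5ccccc5COc1ccc([C@@H]2C[C@@H](c3c(OCc5ccccc5)cc(OCc5ccccc5)c4c3O[C@H](c3ccc(OCc5ccccc5)cc3)[C@H](OC(C)=O)[C@H]4c3c(OCc5ccccc5)cc(OCc5ccccc5)c4c3O[C@H](c3ccc(OCc5ccccc5)cc3)[C@H](OCc5ccccc5)C4)c3ccc(OCc5ccccc5)cc3O2)cc1
A7 | alternative 3 | diaryl carbinol linking C4a of the upper-substituted middle ring A phenol to C8 of 3,5,7,4′-tetra-O-benzylepiafzelechin | c5ccccc5COc1ccc([C@@H]2C[C@@H](c3c(OCc5ccccc5)cc(OCc5ccccc5)c(C(O)c4c(OCc5ccccc5)cc(OCc5ccccc5)c6c4O[C@H](c4ccc(OCc5ccccc5)cc4)[C@H](OCc5ccccc5)C6)c3O)c3ccc(OCc5ccccc5)cc3O2)cc1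
A8 | alternative 3 | (Z)-2-[4-(benzyloxy)phenyl]ethenyl acetate | CC(=O)O/C=C\c1ccc(OCc2ccccc2)cc1
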